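**Retrosynthetic overview**
1. Last ring: the C8–C9 bond is made by an iron-hydride hydrogen-atom-transfer radical cyclisation (7-endo) onto a vinyl ketone; this closes the seven-membered ring, creates quaternary C8 and turns a =CH2 into the C8 methyl.
2. Enabling feature: an exocyclic methylene on C8, the one-carbon bridge of the bicyclo[3.1.1]heptane flanked by the bridgeheads C3 and C7, sits 1,3 across the cyclobutane (C2–C3–C8–C7) from the pseudo-axial C2 arm that ends in the vinyl ketone C11(=O)–C10=C9.
3. Cyclobutane: the C2–C7 bond comes from π-assisted ionisation of a C2 triflate in a cyclohexene, with the C8 cation ending as C8=CH2.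
4. C3–C2 bond: syn-aldol union of (R)-5-methylcyclohexenone (its methyl, the later C4 methyl, fixes the cage handedness and is erased at the end) with an aldehyde that carries quaternary C1 (Evans aldol, then Fráter–Seebach alkylation).
5. Ring order: six-membered ring (bought) → cyclobutane (step 11) → seven-membered ring (step 14); directed C11 reduction, the two esters and the enone C4=C5 come last.

Key step: step 14

Locants used below (target): C1 = C(CH3)(CH2O–); C2 = cyclobutane CH next to C1; C3 and C7 = bridgehead CH (C3 next to C4, C7 next to the carbonyl C6); C4(CH3)=C5–C6(=O) = enone; C8 = quaternary cyclobutane carbon with CH3; C9, C10 = ring CH2; C11 = CH–OAc.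

Assumption: 11 is bought as such (it is also the known three-step degradation product of (R)-pulegone); the carbinol configurations drawn at C8 in 14 and at C6 in 15–19 are the expected ones but are of no consequence, because both carbons become planar later.

**Route**

Step 1
Reactants: 1 (R)-4-benzyl-3-propanoyl-1,3-oxazolidin-2-one; 2 acrolein
Product: 4 (4R)-4-benzyl-3-[(2R,3S)-3-hydroxy-2-methylpent-4-enoyl]-1,3-oxazolidin-2-one, via dibutylboron Z-enolate 3 (not isolated)
Conditions: Bu2BOTf, i-Pr2NEt, CH2Cl2, 0 °C; 2, −78 → 0 °C; then pH 7 buffer, MeOH, H2O2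
Reagents that add atoms: none
Why: Evans syn-aldol; the Z-boron enolate reacts through a Zimmerman–Traxler chair under auxiliary control, so the (R)-auxiliary should give the (2R,3S) adduct and with it the (S)-carbinol (later C11) that steers the quaternary centre in step 3.

Step 2
Reactants: 4
Product: 5 methyl (2R,3S)-3-hydroxy-2-methylpent-4-enoate
Conditions: NaOMe (cat.), MeOH, 0 °C
Reagents that add atoms: methanol, CO
Why: Methoxide transesterification at the exocyclic imide carbonyl should free the methyl ester and the recoverable auxiliary without touching the carbinol centre.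

Step 3
Reactants: 5
Product: 7 methyl (2S,3S)-2-[(benzyloxy)methyl]-3-hydroxy-2-methylpent-4-enoate, via dilithium alkoxide-enolate 6 (not isolated)
Conditions: LDA (2.2 equiv), THF, −78 → −20 °C; BnOCH2Cl, −78 °C; then H2O
Reagents that add atoms: benzyl chloromethyl ether, ClCOCc1ccccc1
Why: Fráter–Seebach alkylation; the chelated alkoxide-enolate (old α-centre erased) is attacked on the face away from the vinyl-bearing carbinol substituent, so the benzyloxymethyl group should enter anti to the hydroxyl and set quaternary C1.

Step 4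
Reactants: 7
Product: 8 methyl (2S,3S)-2-[(benzyloxy)methyl]-3-[(tert-butyldimethylsilyl)oxy]-2-methylpent-4-enoate
Conditions: TBSOTf, 2,6-lutidine, CH2Cl2, 0 °C
Reagents that add atoms: tert-butyldimethylsilyl triflate, CC(C)(C)[Si](C)(C)OS(=O)(=O)C(F)(F)F
Why: Silyl triflate silylation is the standard way to protect a hindered secondary allylic alcohol next to a quaternary carbon.

Step 5
Reactants: 8
Product: 9 (2S,3S)-2-[(benzyloxy)methyl]-3-[(tert-butyldimethylsilyl)oxy]-2-methylpent-4-en-1-ol
Conditions: i-Bu2AlH, CH2Cl2, −78 → 0 °C; aq. Rochelle salt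
Reagents that add atoms: none
Why: Aluminium hydride reduction of the hindered ester to the primary alcohol leaves the silyl and benzyl ethers and the alkene intact.

Step 6
Reactants: 9
Product: 10 (2S,3S)-2-[(benzyloxy)methyl]-3-[(tert-butyldimethylsilyl)oxy]-2-methylpent-4-enal
Conditions: Dess–Martin periodinane, NaHCO3, CH2Cl2, rt
Reagents that add atoms: none
Why: Dess–Martin oxidation gives the aldehyde, which has a quaternary α-carbon and therefore cannot epimerise or enolise.

Step 7
Reactants: 11 (R)-5-methylcyclohex-2-en-1-one; 10 aldehyde from step 6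
Product: 13 syn-aldol adduct (5R)-6-[1-hydroxy-2-(benzyloxymethyl)-3-(tert-butyldimethylsilyloxy)-2-methylpent-4-enyl]-5-methylcyclohex-2-en-1-one (side chain trans to the 5-methyl), via zirconocene chloride enolate 12 (not isolated)
Conditions: LDA, THF, −78 °C; Cp2ZrCl2, −78 → −40 °C; 10, −78 °C; then H2O
Reagents that add atoms: none
Why: Directed aldol addition; kinetic deprotonation occurs at the α′ carbon (later C3), the aldehyde should enter trans to the neighbouring methyl (this fixes C3 and the handedness of the cage), and zirconium enolates give syn aldols even from E (cyclic) enolates, which supplies the C2 epimer that step 11 needs.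

Step 8
Reactants: 13
Product: 14 tertiary allylic alcohol (methyl added to the ring carbonyl carbon, later C8; 1-methylcyclohex-2-en-1-ol form of 13)
Conditions: MeLi (3 equiv), THF, −78 °C; then H2O
Reagents that add atoms: methyllithium, [Li]C
Why: 1,2-Addition of methyllithium to the enone carbonyl (after deprotonation of the free hydroxyl) brings in the future C8 methyl; attack should occur anti to the neighbouring side chain, and the new centre is erased in step 9.

Step 9
Reactants: 14
Product: 15 transposed diol (secondary allylic C6–OH, trisubstituted alkene C7=C8–CH3, free C2–OH)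
Conditions: Ph3SiOReO3 (2 mol %), Et2O, 0 °C
Reagents that add atoms: none
Why: Perrhenate-catalysed 1,3-transposition of the tertiary allylic alcohol ([3,3] shift of the allyl perrhenate ester) should run toward the more substituted alkene, moving oxygen to C6 and putting the nucleophilic C7=C8 double bond in place.

Step 10
Reactants: 15
Product: 16 C6 tert-butyldimethylsilyl ether of 15 (C2–OH free)
Conditions: TBSCl, imidazole, DMF, 0 °C
Reagents that add atoms: tert-butyldimethylsilyl chloride, CC(C)(C)[Si](C)(C)Cl
Why: Silylation should select the accessible allylic C6 hydroxyl, because the C2 hydroxyl is flanked by quaternary C1 and the ring methine C3.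

Step 11
Reactants: 16
Product: 18 6-methylenebicyclo[3.1.1]heptane (cyclobutane C2–C3–C8–C7 closed; C8=CH2; C6–OTBS; C1 arm anti to the three-carbon bridge), via C2 triflate 17 (not isolated)
Conditions: Tf2O, 2,6-di-tert-butyl-4-methylpyridine, CH2Cl2, −78 °C; then (CF3)2CHOH, −40 → 0 °C
Reagents that add atoms: none
Why: Proposed new method: ionisation of the secondary triflate should be assisted by the homoallylic C7=C8 double bond, C7 attacking C2 from the rear with inversion so that the charge appears at C8 as a tertiary 1-methylcyclobutyl-type cation, which can lose a proton only from its methyl group because both neighbours are bridgeheads and so gives the exocyclic methylene; the closest known reaction types are the solvolytic homoallyl-to-cyclobutyl rearrangement (3-methylbut-3-enyl sulfonates give 1-methylcyclobutyl products) and the cyclohexenylmethyl/norcaranyl/norpinyl cation manifold; the syn C2 configuration from step 7 places the C1 arm anti to the C4–C5–C6 bridge, and the two β-oxygenated arms on C1 should disfavour 1,2-shifts.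

Step 12
Reactants: 18
Product: 19 diol (C6–OH and allylic C11–OH free)
Conditions: Bu4NF, THF, rt → 40 °C
Reagents that add atoms: none
Why: Fluoride desilylation removes both silyl ethers while the benzyl ether and the two alkenes stay untouched.

Step 13
Reactants: 19
Product: 20 diketone (C6 ketone; vinyl ketone C11(=O)–C10=C9; C8=CH2)
Conditions: Dess–Martin periodinane, NaHCO3, CH2Cl2, 0 °C → rt
Reagents that add atoms: none
Why: Dess–Martin oxidation of both secondary alcohols gives the acceptor vinyl ketone and the C6 ketone, whose β,γ-alkene cannot move into conjugation because C7 is a bridgehead.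

Step 14
Reactants: 20
Product: 21 tricyclic diketone (seven-membered ring closed; quaternary C8 with CH3; ketones at C6 and C11; C1–CH2OBn)
Conditions: Fe(acac)3 (30 mol %), PhSiH3 (slow addition), EtOH/(CH2OH)2 5:1, 60 °C, 5 mM
Reagents that add atoms: none
Why: Hydrogen-atom transfer from the iron hydride (from Fe(acac)3 and PhSiH3) to the CH2 terminus of the C8 methylene gives the tertiary cyclobutyl radical at C8 and at the same time creates the C8 methyl; this nucleophilic radical adds to the terminal carbon C9 of the tethered vinyl ketone, and the α-keto radical is reduced to the enolate and protonated. The closest known reaction type is the iron-hydride-initiated reductive olefin–enone coupling (Giese-type radical conjugate addition), which is established for quaternary carbons, also intramolecularly. The seven-membered ring closes in the 7-endo-trig mode, because 6-exo attack at C10 would be polarity-mismatched and give a primary radical. C8 is the only new stereocentre: the vinyl ketone hangs from the pseudo-axial C2 arm and can reach only the face of the planar radical on that side, so C9 must end cis to C1 and the methyl anti; this is a syn delivery that a cationic or backside strain-release closure could not give, which is why a radical is used. The step needs hydrogen-atom transfer to the electron-rich 1,1-disubstituted alkene instead of the enone, and cyclisation faster than reduction of the radical; C8 lies between the bridgeheads C3 and C7, so the radical can neither revert to an endocyclic alkene nor open the cyclobutane, and high dilution with slow silane addition favours ring closure.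

Step 15
Reactants: 21
Product: 22 hydroxy diketone (free C1–CH2OH)
Conditions: H2 (1 atm), Pd/C, EtOAc, rt
Reagents that add atoms: none
Why: Hydrogenolysis removes the benzyl ether at a stage where the molecule has no alkene, and the ketones are not reduced under these conditions.

Step 16
Reactants: 22
Product: 23 keto diol (C11–OH cis to the C1 methyl and trans to CH2OH; C6 ketone kept)
Conditions: Me4NBH(OAc)3, MeCN/AcOH, −20 °C
Reagents that add atoms: none
Why: Hydroxyl-directed reduction (Evans–Saksena type); the acetoxyborohydride bound to the CH2OH oxygen delivers hydride to C11 from the CH2OH face, which should place the new hydroxyl trans to CH2OH, and the C6 ketone has no directing group and should not react.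

Step 17
Reactants: 23; 24 angelic acid ((Z)-2-methylbut-2-enoic acid)
Product: 26 primary angelate (C1–CH2O–angeloyl; C11–OH free), via angelic 2,4,6-trichlorobenzoic anhydride 25 (not isolated)
Conditions: 24, 2,4,6-Cl3C6H2COCl, Et3N, toluene, rt; then 23, 75 °C
Reagents that add atoms: none
Why: Yamaguchi-type mixed-anhydride esterification acylates the primary hydroxyl in preference to the hindered neopentyl-type C11 hydroxyl, and running it without a nucleophilic catalyst should avoid Z-to-E isomerisation of the angelate.

Step 18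
Reactants: 26
Product: 27 angelate acetate (C11–OAc; saturated C6 ketone)
Conditions: Ac2O, DMAP (cat.), pyridine, rt
Reagents that add atoms: acetic anhydride, CC(=O)OC(C)=O
Why: Standard acetylation of the remaining secondary alcohol with retention at C11.

Step 19
Reactants: 27
Product: 29 CNP0374220.2 (target), via C5=C6 trimethylsilyl enol ether 28 (not isolated)
Conditions: TMSOTf, Et3N, CH2Cl2, 0 °C; then Pd(OAc)2, MeCN, rt
Reagents that add atoms: none
Why: Saegusa–Ito oxidation; soft enolisation of the only ketone can go only toward C5 because C7 is a bridgehead, and palladium-mediated dehydrogenation with loss of the C4 hydrogen (on the less hindered face, syn to palladium) should give the β-methyl enone C4=C5 while the esters stay untouched.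

**Compound list**
1 | (R)-4-benzyl-3-propanoyl-1,3-oxazolidin-2-one | CCC(=O)N1[C@H](Cc2ccccc2)COC1=O | starting material
2 | acrolein | C=CC=O | starting material
3 | dibutylboron Z-enolate of 1 | CCCCB(CCCC)O/C(=C\C)N1[C@H](Cc2ccccc2)COC1=O | intermediate
4 | (4R)-4-benzyl-3-[(2R,3S)-3-hydroxy-2-methylpent-4-enoyl]-1,3-oxazolidin-2-one | O=C([C@H](C)[C@@H](O)C=C)N1[C@H](Cc2ccccc2)COC1=O | intermediate
5 | methyl (2R,3S)-3-hydroxy-2-methylpent-4-enoate | COC(=O)[C@H](C)[C@@H](O)C=C | intermediate
6 | dilithium alkoxide-enolate of 5 | [Li+].[Li+].[O-]/C(OC)=C(/C)[C@@H]([O-])C=C | intermediate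
7 | methyl (2S,3S)-2-[(benzyloxy)methyl]-3-hydroxy-2-methylpent-4-enoate | COC(=O)[C@@](C)(COCc1ccccc1)[C@@H](O)C=C | intermediate
8 | methyl (2S,3S)-2-[(benzyloxy)methyl]-3-[(tert-butyldimethylsilyl)oxy]-2-methylpent-4-enoate | COC(=O)[C@@](C)(COCc1ccccc1)[C@@H](O[Si](C)(C)C(C)(C)C)C=C | intermediate
9 | (2S,3S)-2-[(benzyloxy)methyl]-3-[(tert-butyldimethylsilyl)oxy]-2-methylpent-4-en-1-ol | OC[C@@](C)(COCc1ccccc1)[C@@H](O[Si](C)(C)C(C)(C)C)C=C | intermediate
10 | (2S,3S)-2-[(benzyloxy)methyl]-3-[(tert-butyldimethylsilyl)oxy]-2-methylpent-4-enal | O=C[C@@](C)(COCc1ccccc1)[C@@H](O[Si](C)(C)C(C)(C)C)C=C | intermediate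
11 | (R)-5-methylcyclohex-2-en-1-one | C[C@@H]1CC=CC(=O)C1 | starting material
12 | zirconocene chloride enolate of 11 (cross-conjugated, α′) | C[C@@H]1CC=CC(O[Zr](Cl)(C2C=CC=C2)C2C=CC=C2)=C1 | intermediate
13 | syn-aldol adduct: (5R)-5-methylcyclohex-2-en-1-one with the C2-carbinol chain at C6, trans to the methyl; chain centres as in 10 | O=C1C=CC[C@@H](C)[C@@H]1[C@@H](O)[C@@](C)(COCc1ccccc1)[C@@H](O[Si](C)(C)C(C)(C)C)C=C | intermediate
14 | tertiary allylic alcohol: 13 with CH3 and OH on the former carbonyl carbon (later C8), methyl trans to the side chain | C[C@@]1(O)C=CC[C@@H](C)[C@@H]1[C@@H](O)[C@@](C)(COCc1ccccc1)[C@@H](O[Si](C)(C)C(C)(C)C)C=C | intermediate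
15 | transposed diol: C6–OH, C7=C8(CH3), side chain on C3 trans to the C4 methyl, C2–OH free | O[C@H]1C=C(C)[C@@H]([C@@H](O)[C@@](C)(COCc2ccccc2)[C@@H](O[Si](C)(C)C(C)(C)C)C=C)[C@H](C)C1 | intermediate
16 | C6 tert-butyldimethylsilyl ether of 15 | CC(C)(C)[Si](C)(C)O[C@H]1C=C(C)[C@@H]([C@@H](O)[C@@](C)(COCc2ccccc2)[C@@H](O[Si](C)(C)C(C)(C)C)C=C)[C@H](C)C1 | intermediate
17 | C2 trifluoromethanesulfonate of 16 | CC(C)(C)[Si](C)(C)O[C@H]1C=C(C)[C@@H]([C@@H](OS(=O)(=O)C(F)(F)F)[C@@](C)(COCc2ccccc2)[C@@H](O[Si](C)(C)C(C)(C)C)C=C)[C@H](C)C1 | intermediate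
18 | 6-methylenebicyclo[3.1.1]heptane: C8=CH2, C6–OTBS, C4–CH3, C2 carrying the C1 arm (CH3, CH2OBn, CH(OTBS)CH=CH2) anti to the three-carbon bridge | C=C1[C@@H]2[C@H](C)C[C@@H](O[Si](C)(C)C(C)(C)C)[C@H]1[C@@H]2[C@@](C)(COCc1ccccc1)[C@@H](O[Si](C)(C)C(C)(C)C)C=C | intermediate
19 | diol from 18 (C6–OH, C11–OH) | C=C1[C@@H]2[C@H](C)C[C@@H](O)[C@H]1[C@@H]2[C@@](C)(COCc1ccccc1)[C@@H](O)C=C | intermediate
20 | diketone: C6 ketone, C8=CH2, C1 arm ending in the vinyl ketone | C=C1[C@@H]2[C@H](C)CC(=O)[C@H]1[C@@H]2[C@@](C)(COCc1ccccc1)C(=O)C=C | intermediate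
21 | tricyclic diketone: longipinane skeleton, C6 and C11 ketones, C8–CH3, C1–CH2OBn, C4–H(CH3) | O=C1CC[C@@]2(C)[C@@H]3[C@H](C)CC(=O)[C@H]2[C@@H]3[C@@]1(C)COCc1ccccc1 | intermediate
22 | hydroxy diketone (C1–CH2OH) | O=C1CC[C@@]2(C)[C@@H]3[C@H](C)CC(=O)[C@H]2[C@@H]3[C@@]1(C)CO | intermediate
23 | keto diol (C11–OH cis to C1–CH3; C6 ketone) | O[C@@H]1CC[C@@]2(C)[C@@H]3[C@H](C)CC(=O)[C@H]2[C@@H]3[C@@]1(C)CO | intermediate
24 | angelic acid | C/C=C(/C)C(=O)O | starting material
25 | angelic 2,4,6-trichlorobenzoic anhydride | C/C=C(/C)C(=O)OC(=O)c1c(Cl)cc(Cl)cc1Cl | intermediate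
26 | primary angelate of 23 | O[C@@H]1CC[C@@]2(C)[C@@H]3[C@H](C)CC(=O)[C@H]2[C@@H]3[C@@]1(C)COC(=O)/C(C)=C\C | intermediate
27 | C11 acetate of 26 (saturated C6 ketone) | CC(=O)O[C@@H]1CC[C@@]2(C)[C@@H]3[C@H](C)CC(=O)[C@H]2[C@@H]3[C@@]1(C)COC(=O)/C(C)=C\C | intermediate
28 | C5=C6 trimethylsilyl enol ether of 27 | CC(=O)O[C@@H]1CC[C@@]2(C)[C@@H]3[C@H](C)C=C(O[Si](C)(C)C)[C@H]2[C@@H]3[C@@]1(C)COC(=O)/C(C)=C\C | intermediate
29 | CNP0374220.2 | CC(=O)O[C@@H]1CC[C@@]2(C)[C@@H]3C(C)=CC(=O)[C@H]2[C@@H]3[C@@]1(C)COC(=O)/C(C)=C\C | target

**Count and risks**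
Total step count: 19. Longest linear sequence: 19 (steps 1–19; 11 and 24 enter as bought materials at steps 7 and 17).

Three steps most likely to fail:

1. Step 11 (bears the label). What may go wrong: loss of the triflate by elimination toward the allylic C3–H, a 1,2-shift from C1, or capture of the cation without four-membered ring closure. Fallback (known chemistry; the cyclobutane is closed by an enolate instead of a cation): setting out from 15, MnO2 in CH2Cl2 oxidises only the allylic C6 hydroxyl to give the enone with free C2 hydroxyl F1. MsCl/Et3N then gives the C2 mesylate F2. With t-BuOK in t-BuOH/THF the extended dienolate forms by deprotonation of the C8 methyl and is alkylated at its α-carbon C7 by C2 with inversion (deconjugative intramolecular enolate alkylation, the classical entry to bicyclo[3.1.1]heptanones, here slowed by the hindered C2), giving the 6-methylene ketone F3. Bu4NF frees the C11 alcohol F4, and Dess–Martin oxidation gives 20, where the route is rejoined.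

2. Step 14. What may go wrong: reduction of the C8 radical by iron hydride or silane before it cyclises (net hydrogenation of the methylene), or hydrogen-atom transfer to the vinyl ketone. Fallback (known chemistry; the same radical is made by photoredox fragmentation of a tertiary oxalate, with no hydride donor present): setting out from 18, Mukaiyama hydration (Mn(dpm)3, PhSiH3, O2, i-PrOH) of the strained 1,1-disubstituted alkene gives the tertiary C8 alcohol F5. Bu4NF gives the triol F6, and Dess–Martin oxidation of the two secondary alcohols gives the hydroxy diketone F7. (COCl)2 followed by aqueous CsHCO3 gives the caesium oxalate F8. Blue-light irradiation with Ir[dF(CF3)ppy]2(dtbbpy)PF6 in DME/DMF/H2O at 60 °C expels two CO2, the C8 radical closes 7-endo on C9, and 21 is reached.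

3. Step 7. What may go wrong: sluggish addition of the bulky zirconium enolate to the neopentyl-type aldehyde and erosion of syn selectivity, which would feed the wrong C2 epimer into step 11. Fallback (known chemistry; C2 is set by reduction instead of by the aldol): setting out from 11 and 10, the lithium enolate (LDA, THF, −78 °C, no zirconium) gives the anti aldol adduct F9. Steps 8, 9 and 10 applied unchanged give the tertiary allylic alcohol F10, the transposed diol F11 and the C6 silyl ether F12. Dess–Martin oxidation gives the C2 ketone F13. Zn(BH4)2 in Et2O at −20 °C, chelated between the ketone and the benzyloxy oxygen, should deliver hydride from the methyl side of C1 and give 16.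

Further compounds
F1 | step 11 | enone with free C2 hydroxyl (C6 ketone, C7=C8) | O=C1C=C(C)[C@@H]([C@@H](O)[C@@](C)(COCc2ccccc2)[C@@H](O[Si](C)(C)C(C)(C)C)C=C)[C@H](C)C1
F2 | step 11 | C2 mesylate of F1 | O=C1C=C(C)[C@@H]([C@@H](OS(C)(=O)=O)[C@@](C)(COCc2ccccc2)[C@@H](O[Si](C)(C)C(C)(C)C)C=C)[C@H](C)C1
F3 | step 11 | 6-methylene ketone (C6 ketone, C8=CH2, C11–OTBS) | C=C1[C@@H]2[C@H](C)CC(=O)[C@H]1[C@@H]2[C@@](C)(COCc1ccccc1)[C@@H](O[Si](C)(C)C(C)(C)C)C=C
F4 | step 11 | C11 alcohol from F3 | C=C1[C@@H]2[C@H](C)CC(=O)[C@H]1[C@@H]2[C@@](C)(COCc1ccccc1)[C@@H](O)C=C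
F5 | step 14 | tertiary C8 alcohol (hydrate of 18) | C[C@@]1(O)[C@@H]2[C@H](C)C[C@@H](O[Si](C)(C)C(C)(C)C)[C@H]1[C@@H]2[C@@](C)(COCc1ccccc1)[C@@H](O[Si](C)(C)C(C)(C)C)C=C
F6 | step 14 | triol from F5 | C[C@@]1(O)[C@@H]2[C@H](C)C[C@@H](O)[C@H]1[C@@H]2[C@@](C)(COCc1ccccc1)[C@@H](O)C=C
F7 | step 14 | hydroxy diketone (C8–OH, C6 ketone, vinyl ketone) | C[C@@]1(O)[C@@H]2[C@H](C)CC(=O)[C@H]1[C@@H]2[C@@](C)(COCc1ccccc1)C(=O)C=C
F8 | step 14 | caesium oxalate of F7 | C[C@@]1(OC(=O)C(=O)[O-])[C@@H]2[C@H](C)CC(=O)[C@H]1[C@@H]2[C@@](C)(COCc1ccccc1)C(=O)C=C.[Cs+]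
F9 | step 7 | anti aldol adduct (C2 epimer of 13) | O=C1C=CC[C@@H](C)[C@@H]1[C@H](O)[C@@](C)(COCc1ccccc1)[C@@H](O[Si](C)(C)C(C)(C)C)C=C
F10 | step 7 | tertiary allylic alcohol (C2 epimer of 14) | C[C@@]1(O)C=CC[C@@H](C)[C@@H]1[C@H](O)[C@@](C)(COCc1ccccc1)[C@@H](O[Si](C)(C)C(C)(C)C)C=C
F11 | step 7 | transposed diol (C2 epimer of 15) | O[C@H]1C=C(C)[C@@H]([C@H](O)[C@@](C)(COCc2ccccc2)[C@@H](O[Si](C)(C)C(C)(C)C)C=C)[C@H](C)C1
F12 | step 7 | C6 silyl ether (C2 epimer of 16) | CC(C)(C)[Si](C)(C)O[C@H]1C=C(C)[C@@H]([C@H](O)[C@@](C)(COCc2ccccc2)[C@@H](O[Si](C)(C)C(C)(C)C)C=C)[C@H](C)C1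
F13 | step 7 | C2 ketone | CC(C)(C)[Si](C)(C)O[C@H]1C=C(C)[C@@H](C(=O)[C@@](C)(COCc2ccccc2)[C@@H](O[Si](C)(C)C(C)(C)C)C=C)[C@H](C)C1
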